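All runs stem from a simulated flask for substances that don't exist.

The alder run ends with a leftover: at 12.0 h it still holds 89.3% of its starting material, yet its target has slowed from 0.0121 M h⁻¹ between 3.00 h and 5.00 h to 0.00440 M h⁻¹ between 8.00 h and 12.0 h, which is less.

all flasks: partner 0.475 M; free catalyst 2.5 mM
- oak: starting material 0.70 M; second substrate 0.25 M; temperature 25 °C; run made earlier
- alder: starting material 1.1 M; second substrate 0.25 M; temperature 58 °C; run made earlier
- cedar: starting material 0.50 M; second substrate 0.12 M; temperature 25 °C; run made earlier
- gamma: starting material 0.50 M; second substrate 0.250 M; temperature 40 °C; time 2.0 d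
- eta: starting material 0.50 M; second substrate 0.250 M; temperature 70 °C; time 2.0 d
- epsilon: starting material 0.50 M; second substrate 0.250 M; temperature 10 °C; time 2.0 d

oak run (percent of the starting material charged)

| time / d | target / % | starting material / % |
|---|---|---|
| 0.500 | 2.6 | 96.5 |
| 1.04 | 3.5 | 95.7 |
| 1.25 | 5.9 | 93.5 |
| 2.00 | 8.0 | 90.2 |
| 2.50 | 9.8 | 91.4 |

alder run (percent of the starting material charged)

| time / h | target / % | starting material / % |
|---|---|---|
| 1.00 | 2.9 | 98.5 |
| 3.00 | 5.1 | 96.0 |
| 5.00 | 7.3 | 92.6 |
| 8.00 | 8.9 | 90.2 |
| 12.0 | 10.5 | 89.3 |

cedar run (percent of the starting material charged)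

| time / d | target / % | starting material / % |
|---|---|---|
| 0.208 | 1.9 | 96.1 |
| 0.625 | 3.9 | 94.8 |
| 1.04 | 6.7 | 93.2 |
| 1.67 | 8.3 | 89.3 |
| 2.50 | 13.5 | 86.8 |

(each reading ± 1 percentage point)



* the best flask by amount of target, in percent of the starting material charged; "all alike" if 1.5 percentage points covers them all (gamma / eta / epsilon / all alike)
* amount of target at the end, in percent of the starting material charged, gamma
* amount of target at the end, in percent of the starting material charged, eta
* amount of target at the end, in percent of the starting material charged, epsilon

I turn the settings one at a time. Starting material and second substrate come first. By hand, a rate that follows them separates oak from cedar, since oak has twice cedar's second substrate and more starting material. The readings don't separate them: at 2.50 d oak holds 0.0686 M of target and cedar 0.0675 M, alike within the scatter.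

Heat comes next. By hand it multiplies the rate, and the readings go that way: oak at 25 °C averages 0.0274 M d⁻¹, while alder at 58 °C, which also holds more starting material, makes 0.290 M d⁻¹ between 1.00 h and 5.00 h, ten times that.

Time comes last. By hand, more time gives more target, but alder slows with its starting material still standing. So I look at the reagent charged in the smaller amount, the catalyst at 2.5 mM, far less than second substrate, and count target against it:

N = c(target) / c(catalyst charged)

oak, 2.50 d: N = 27.4

alder, 12.0 h: N = 46.2

I carry N, the turnover number, target made per catalyst charged, and take alder's value as a reading of what a catalyst has delivered by that run's last reading. Held at that reading, gamma's charge gives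

y = N c(catalyst charged) / c(starting material) = 23.1%

so this is my estimate for gamma, and no bound.

The forecast reads alder as “catalyst death, kd about 0.15/h, with a ceiling near 0.14 M”. It names gamma best and gives gamma 32%, eta 16%, epsilon 2.3%. Its gamma means N = 64.0, more than my 46.2, so here we differ.

The best flask is gamma, with 15.6%, against 11.6% in eta and 3.38% in epsilon.

    starting material + free catalyst ⇌ catalyst intermediate A (K = 0.854 M⁻¹, k = 14.1 M⁻¹ min⁻¹, Ea = 57.0 kJ mol⁻¹, ΔH = −20.0 kJ mol⁻¹)
    partner + catalyst intermediate A → free catalyst + target (k = 0.231 M⁻¹ min⁻¹, Ea = 74.0 kJ mol⁻¹)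
    second substrate + free catalyst ⇌ catalyst intermediate B (K = 1.42 M⁻¹, k = 0.257 M⁻¹ min⁻¹, Ea = 72.0 kJ mol⁻¹, ΔH = 16.0 kJ mol⁻¹)
    partner + catalyst intermediate B → free catalyst + second product (k = 0.678 M⁻¹ min⁻¹, Ea = 67.0 kJ mol⁻¹)
    partner + catalyst intermediate B → spent catalyst (k = 0.0196 M⁻¹ min⁻¹, Ea = 63.0 kJ mol⁻¹)
    (constants at 40 °C)

The forecast stands 16 percentage points high on gamma. In gamma N is 31.2 at 2.00 d, less than alder's 46.2, with 80.9% of the catalyst spent. The neighbour of gamma charged with 1.2 M of partner gives 32.2% at 2.00 d. With 90.2% of its catalyst spent, its N = 64.5, more than alder's 46.2.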